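**Assumption:** atom labels follow hexaprenyl numbering (ring = C1–C14, C14 = ring CH, C15 = carbinol carbon, C16–C24 = side chain). Sulfonyl-bearing carbons are carried as epimer mixtures because both sulfones are removed at the end.

## Retrosynthetic overview

1. Target ⇐ bis-sulfone 14 by removing two allylic sulfones (C1 and C17).
2. C16–C17 bond ⇐ lithiated geranyl sulfone + macrocyclic hydroxy tosylate 11 (C15–O bond never broken).
3. The only ring (14-membered) is closed at C1–C14 by intramolecular SN2 opening of a cis-(14R,15S)-epoxide by the C1 allyl sulfone anion. Inversion sets C14; C15 comes from the epoxide.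
4. cis-Epoxy alcohol ⇐ Sharpless epoxidation of a Z-allylic alcohol, itself from B-alkyl Suzuki coupling (C13–C14) with (Z)-3-iodo-2-methylprop-2-en-1-ol.
5. Diene for the Suzuki step ⇐ farnesyl bromide (sulfinate alkylation, SeO2 oxidation, methylenation).

The trans-epoxide from an all-E chain would give the wrong C14/C15 relative configuration, which is why the Z-alkene is built deliberately.

## Route

**Step 1**
Reactants: 1 (2E,6E)-farnesyl bromide; 2 sodium benzenesulfinate
Product: 3 (2E,6E)-farnesyl phenyl sulfone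
Conditions: PhSO2Na, DMF, rt
Reagents that add atoms: sodium benzenesulfinate, [Na+].[O-]S(=O)c1ccccc1
Why: SN2 S-alkylation of sulfinate by the primary allylic bromide installs the group that later stabilises the C1 carbanion and survives every oxidation in the route.

**Step 2**
Reactants: 3
Product: 4 (2E,6E,10E)-2,6,10-trimethyl-12-(phenylsulfonyl)dodeca-2,6,10-trienal
Conditions: SeO2 (cat.), t-BuOOH, salicylic acid (cat.), CH2Cl2, rt; then MnO2, CH2Cl2 (crude mixture telescoped)
Reagents that add atoms: selenium dioxide, O=[Se]=O (oxygen source); tert-butyl hydroperoxide, CC(C)(C)OO (re-oxidant)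
Why: SeO2 allylic oxidation (ene/[2,3]) selects the E-methyl of the electron-rich terminal isopropylidene (C2=C3 is deactivated by the sulfone), and MnO2 converges the alcohol/aldehyde mixture to the E-enal.

**Step 3**
Reactants: 4
Product: 5 [(2E,6E,10E)-3,7,11-trimethyltrideca-2,6,10,12-tetraen-1-yl] phenyl sulfone
Conditions: CH2I2, Zn, Ti(OiPr)4, THF, rt
Reagents that add atoms: diiodomethane, ICI
Why: Takai-type Zn/Ti methylenation is non-basic, so the acidic α-sulfonyl CH2 is untouched while the enal becomes the terminal 1,3-diene.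

**Step 4**
Reactants: 6 propargyl alcohol
Product: 7 (Z)-3-iodo-2-methylprop-2-en-1-ol
Conditions: MeMgBr (2.5 equiv), CuI (10 mol%), THF, −10 °C → rt; then I2, −78 °C → rt
Reagents that add atoms: methylmagnesium bromide, C[Mg]Br; iodine, II
Why: Cu-catalysed anti-carbomagnesiation of the propargylic alkoxide puts Me on C2 and Mg on C3 in a chelate, and iodinolysis with retention gives the iodide cis to CH2OH.

**Step 5**
Reactants: 5; 7
Product: 8 (2Z,6E,10E,14E)-2,6,10,14-tetramethyl-16-(phenylsulfonyl)hexadeca-2,6,10,14-tetraen-1-ol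
Conditions: 5, 9-BBN, THF, 0 °C → rt; then 7, Pd(dppf)Cl2 (5 mol%), AsPh3, Cs2CO3, DMF/H2O, rt
Reagents that add atoms: vinyl iodide 7, OC/C(C)=C\I (9-BBN contributes only H)
Why: 9-BBN hydroborates only the monosubstituted terminal C=C (boron on C13), and B-alkyl Suzuki–Miyaura coupling proceeds with retention of the vinyl iodide geometry, giving the Z-allylic alcohol with C13 cis to CH2OH.

**Step 6**
Reactants: 8
Product: 9 [(2S,3R)-2-methyl-3-[(3E,7E,11E)-3,7,11-trimethyl-13-(phenylsulfonyl)trideca-3,7,11-trien-1-yl]oxiran-2-yl]methanol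
Conditions: Ti(OiPr)4, L-(+)-DET, t-BuOOH, 4 Å MS, CH2Cl2, −20 °C
Reagents that add atoms: tert-butyl hydroperoxide, CC(C)(C)OO
Why: Katsuki–Sharpless epoxidation touches only the allylic-alcohol olefin; L-(+)-tartrate gives the (2S,3R) cis-epoxide (same facial sense as nerol → (2S,3R)-epoxynerol), fixing C15 (S) and the pre-inversion C14 (R), expected about 90% ee for this olefin class.

**Step 7**
Reactants: 9
Product: 10 (2R)-2-[(1S,3E,7E,11E)-4,8,12-trimethyl-2-(phenylsulfonyl)cyclotetradeca-3,7,11-trien-1-yl]propane-1,2-diol (epimers at the sulfonyl carbon)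
Conditions: LiHMDS (2.2 equiv), THF/HMPA, −78 → 25 °C, 0.003 M (slow addition)
Reagents that add atoms: none
Why: The sulfonyl-stabilised allyl anion attacks through its α-carbon (C1) at the secondary epoxide carbon in an intramolecular SN2 epoxide opening, closing the 14-membered ring; inversion at C14 sets the ring stereocentre, while C15 keeps its oxygen and configuration.

**Step 8**
Reactants: 10
Product: 11 (2R)-2-hydroxy-2-[(1S,3E,7E,11E)-4,8,12-trimethyl-2-(phenylsulfonyl)cyclotetradeca-3,7,11-trien-1-yl]propyl 4-methylbenzenesulfonate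
Conditions: TsCl (1.1 equiv), Et3N, DMAP (cat.), CH2Cl2, 0 °C
Reagents that add atoms: p-toluenesulfonyl chloride, Cc1ccc(cc1)S(Cl)(=O)=O
Why: Selective sulfonylation of the primary hydroxyl of a primary/tertiary 1,2-diol activates C16 without touching the tertiary carbinol.

**Step 9**
Reactants: 12 geranyl bromide; 2
Product: 13 (E)-geranyl phenyl sulfone
Conditions: PhSO2Na, DMF, rt
Reagents that add atoms: sodium benzenesulfinate, [Na+].[O-]S(=O)c1ccccc1
Why: SN2 S-alkylation of sulfinate gives the α-selective C17 nucleophile for the side chain.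

**Step 10**
Reactants: 11; 13
Product: 14 (2S,5E)-6,10-dimethyl-4-(phenylsulfonyl)-2-[(1S,3E,7E,11E)-4,8,12-trimethyl-2-(phenylsulfonyl)cyclotetradeca-3,7,11-trien-1-yl]undeca-5,9-dien-2-ol (epimers at both sulfonyl carbons)
Conditions: 13 (3 equiv), n-BuLi, THF/HMPA, −78 °C; add 11; → rt
Reagents that add atoms: geranyl phenyl sulfone 13, CC(C)=CCC/C(C)=C/CS(=O)(=O)c1ccccc1
Why: The tertiary alkoxide closes onto the tosylate to give the 15,16-epoxide in situ, which the lithiated allyl sulfone opens at the CH2 terminus (sulfone alkylation); the C15–O bond is never broken, so C15 is retained.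

**Step 11**
Reactants: 14
Product: 15 colleterpenol, (2S,5E)-6,10-dimethyl-2-[(1R,3E,7E,11E)-4,8,12-trimethylcyclotetradeca-3,7,11-trien-1-yl]undeca-5,9-dien-2-ol
Conditions: PdCl2(dppp) (10 mol%), LiBHEt3 (excess), THF, 0 °C → rt
Reagents that add atoms: none (hydride only)
Why: Pd-catalysed reductive desulfonylation via π-allyl intermediates delivers hydride to the less substituted terminus (C1 and C17), keeping both E-trisubstituted alkenes in place; neither stereocentre is involved.

## Compound list

1 | (2E,6E)-farnesyl bromide | CC(C)=CCC/C(C)=C/CC/C(C)=C/CBr | starting material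
2 | sodium benzenesulfinate | [Na+].[O-]S(=O)c1ccccc1 | starting material
3 | (2E,6E)-farnesyl phenyl sulfone | CC(C)=CCC/C(C)=C/CC/C(C)=C/CS(=O)(=O)c1ccccc1 | intermediate
4 | (2E,6E,10E)-2,6,10-trimethyl-12-(phenylsulfonyl)dodeca-2,6,10-trienal | O=C/C(C)=C/CC/C(C)=C/CC/C(C)=C/CS(=O)(=O)c1ccccc1 | intermediate
5 | [(2E,6E,10E)-3,7,11-trimethyltrideca-2,6,10,12-tetraen-1-yl] phenyl sulfone | C=C/C(C)=C/CC/C(C)=C/CC/C(C)=C/CS(=O)(=O)c1ccccc1 | intermediate
6 | propargyl alcohol | C#CCO | starting material
7 | (Z)-3-iodo-2-methylprop-2-en-1-ol | OC/C(C)=C\I | intermediate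
8 | (2Z,6E,10E,14E)-2,6,10,14-tetramethyl-16-(phenylsulfonyl)hexadeca-2,6,10,14-tetraen-1-ol | OC/C(C)=C\CC/C(C)=C/CC/C(C)=C/CC/C(C)=C/CS(=O)(=O)c1ccccc1 | intermediate
9 | (2S,3R)-cis-epoxy alcohol (name in Step 6) | OC[C@]1(C)O[C@@H]1CC/C(C)=C/CC/C(C)=C/CC/C(C)=C/CS(=O)(=O)c1ccccc1 | intermediate
10 | macrocyclic sulfonyl diol (name in Step 7) | OC[C@](C)(O)[C@H]1C(S(=O)(=O)c2ccccc2)/C=C(\C)CC/C=C(\C)CC/C=C(\C)CC1 | intermediate
11 | primary tosylate of 10 | Cc1ccc(cc1)S(=O)(=O)OC[C@](C)(O)[C@H]1C(S(=O)(=O)c2ccccc2)/C=C(\C)CC/C=C(\C)CC/C=C(\C)CC1 | intermediate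
12 | geranyl bromide | CC(C)=CCC/C(C)=C/CBr | starting material
13 | (E)-geranyl phenyl sulfone | CC(C)=CCC/C(C)=C/CS(=O)(=O)c1ccccc1 | intermediate
14 | bis-sulfone (name in Step 10) | CC(C)=CCC/C(C)=C/C(S(=O)(=O)c3ccccc3)C[C@](C)(O)[C@H]1C(S(=O)(=O)c2ccccc2)/C=C(\C)CC/C=C(\C)CC/C=C(\C)CC1 | intermediate
15 | colleterpenol | CC(C)=CCC/C(C)=C/CC[C@](C)(O)[C@H]1C/C=C(\C)CC/C=C(\C)CC/C=C(\C)CC1 | target

## Step count and risks

Total steps: 11. Longest linear sequence: 9 (Steps 1, 2, 3, 5, 6, 7, 8, 10, 11).

Three steps most likely to fail: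

1. **Step 7 (macrocyclisation).** The sulfone anion may be too weak a nucleophile for a 14-membered epoxide opening, or oligomerise. Fallback: carry C1 as a silyl ether through the epoxidation, protect C16–OH, convert C1–OH to the allylic phenyl sulfide (PhSSPh/Bu3P) and cyclise with the more nucleophilic thio-stabilised allyllithium (s-BuLi/DABCO), removing sulfur with Li/EtNH2 at the end.

2. **Step 10 (side-chain coupling).** The hindered 15,16-epoxide may open slowly, and the ring α-sulfonyl C–H could interfere. Fallback: omit this coupling by building C15 with the full side chain already attached. Use 2-(homogeranyl)-3-iodoprop-2-en-1-ol (iodine cis to the chain) in Step 5, epoxidise with D-(−)-DET, cyclise as before, then convert the CH2OH into the C15 methyl (TsCl, then hydride).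

3. **Step 11 (double desulfonylation).** Hydride regiochemistry, E/Z scrambling, or alkoxide capture of the π-allyl could erode the product. Fallback: remove the ring sulfone at the diol stage (10) and add the side chain as a sulfone-free nucleophile (α-selective geranylbarium or geranyl cuprate on the derived 15,16-epoxide), so no π-allyl chemistry is run on the complete skeleton.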